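**Plan**

1. Retrosynthesis first cuts at the protecting-group level (the phenolic MOM acetal, the aryl acetate back to a silyl ether) and the angelate C–O bond, then cuts the bond between the benzene ring carbon and the C(=CH2) carbon.
2. That last cut leaves an arene with only a C–H at the joining position and a terminal alkynol, (S)-6-methylhept-5-en-1-yn-3-ol; neither partner needs a halide, tin or boron group.
3. Enabling feature: the oxygen on the stereocentre sits directly next to the C(=CH2) carbon. As a magnesium alkoxide it steers the aryl group onto the neighbouring alkyne carbon through a five-membered O–Mg–C=C–C ring, and the phenolic oxygen ortho to the joining ring carbon (as its MOM ether) directs the C–H metalation.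
4. Forward: the two para oxygens on the purchased benzene ring are differentiated (TIPS, MOM), the alkynol is made in four steps, the two are joined, then the angelate, the acetate and the free phenol are set in that order; no ring is built.
5. Stereochemistry: the single stereocentre comes from a Noyori asymmetric transfer hydrogenation of an alkynyl ketone and is not touched afterwards; the Z-alkene of the ester is bought with angelic acid.

Key step: step 8

Remark: 3-methoxy-2-methylphenol, 4-methylpent-3-enoic acid, ethynyltrimethylsilane and angelic acid are taken as purchasable; the (S,S)-Ru catalyst is taken to give the (S)-carbinol, as is usual for alkynyl alkyl ketones.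

**Route**

Step 1
Reactants: 1 3-methoxy-2-methylphenol
Product: 2 triisopropyl(3-methoxy-2-methylphenoxy)silane
Conditions: TIPSCl, imidazole, DMF, rt
Reagents that add atoms: chlorotriisopropylsilane, CC(C)[Si](Cl)(C(C)C)C(C)C
Why: Standard phenol silylation; the bulky TIPS ether survives organolithium and Grignard reagents and does not direct lithiation to its own ortho position.

Step 2
Reactants: 2 triisopropyl(3-methoxy-2-methylphenoxy)silane
Product: 5 2-methoxy-3-methyl-4-[(triisopropylsilyl)oxy]phenol, via aryllithium 3 (not isolated), via lithium aryltrimethoxyborate 4 (not isolated)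
Conditions: n-BuLi, TMEDA, Et2O, 0 °C → rt; B(OMe)3, −78 °C → rt; AcOH, 30% H2O2, 0 °C → rt
Reagents that add atoms: hydrogen peroxide, OO; trimethyl borate, COB(OC)OC (its atoms stay only in 4)
Why: Directed ortho-metalation at the one free position next to the methoxy group (the only effective directing group), followed by borylation and oxidation of the aryl–boron bond, should place the second oxygen para to the silyloxy group.

Step 3
Reactants: 5 2-methoxy-3-methyl-4-[(triisopropylsilyl)oxy]phenol
Product: 6 triisopropyl[3-methoxy-4-(methoxymethoxy)-2-methylphenoxy]silane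
Conditions: MOMCl, i-Pr2NEt, CH2Cl2, 0 °C → rt
Reagents that add atoms: chloromethyl methyl ether, COCCl
Why: O-Alkylation of the phenol to the MOM acetal, which protects this oxygen and serves as the directing group for the later ortho-metalation.

Step 4
Reactants: 7 4-methylpent-3-enoic acid
Product: 9 N-methoxy-N,4-dimethylpent-3-enamide, via acyl imidazole 8 (not isolated)
Conditions: CDI, CH2Cl2, 0 °C → rt; MeNH(OMe)·HCl, rt
Reagents that add atoms: N,O-dimethylhydroxylamine hydrochloride, CNOC.Cl; 1,1'-carbonyldiimidazole, O=C(n1ccnc1)n1ccnc1 (its atoms stay only in 8)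
Why: Weinreb amide formation through the acyl imidazole under near-neutral conditions, which should leave the β,γ-double bond out of conjugation.

Step 5
Reactants: 9 N-methoxy-N,4-dimethylpent-3-enamide; 10 ethynyltrimethylsilane
Product: 13 6-methyl-1-(trimethylsilyl)hept-5-en-1-yn-3-one, via lithium acetylide 11 (not isolated), via tetrahedral lithium adduct 12 (not isolated)
Conditions: 10, n-BuLi, THF, −78 °C; 9, −78 → 0 °C; sat. aq NH4Cl
Reagents that add atoms: none
Why: Weinreb ketone synthesis, in which the chelated tetrahedral adduct prevents over-addition and keeps the acidic α-methylene masked until the mild quench.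

Step 6
Reactants: 13 6-methyl-1-(trimethylsilyl)hept-5-en-1-yn-3-one
Product: 14 (3S)-6-methyl-1-(trimethylsilyl)hept-5-en-1-yn-3-ol
Conditions: Ru[(S,S)-TsDPEN(–H)](p-cymene) (1 mol %), i-PrOH, rt, no added base
Reagents that add atoms: none
Why: Noyori asymmetric transfer hydrogenation of an alkynyl ketone, in which the catalyst's Ru–H/N–H pair delivers hydrogen to one carbonyl face with the alkynyl group in the π-recognition site, so the (S,S)-catalyst should set the (S)-carbinol while the base-free medium spares the skipped enone and both C–C multiple bonds.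

Step 7
Reactants: 14 (3S)-6-methyl-1-(trimethylsilyl)hept-5-en-1-yn-3-ol
Product: 15 (3S)-6-methylhept-5-en-1-yn-3-ol
Conditions: K2CO3 (cat.), MeOH, 0 °C → rt
Reagents that add atoms: none
Why: Base-catalysed methanolysis of the alkynyl C–Si bond, which does not involve the stereocentre.

Step 8
Reactants: 6 triisopropyl[3-methoxy-4-(methoxymethoxy)-2-methylphenoxy]silane; 15 (3S)-6-methylhept-5-en-1-yn-3-ol
Product: 20 (3S)-2-{3-methoxy-2-(methoxymethoxy)-4-methyl-5-[(triisopropylsilyl)oxy]phenyl}-6-methylhepta-1,5-dien-3-ol, via aryllithium 16 (not isolated), via arylmagnesium bromide 17 (not isolated), via chloromagnesium alkoxide 18 (not isolated), via oxamagnesacycle 19 (not isolated)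
Conditions: 6 (2.5 equiv), n-BuLi, Et2O, 0 °C → rt; MgBr2·OEt2, 0 °C; then 15 premixed with i-PrMgCl (1.0 equiv, Et2O, 0 °C), CuI (15 mol %), Et2O–toluene, rt → 40 °C; sat. aq NH4Cl
Reagents that add atoms: none
Why: Ortho-lithiation of 6 next to the OMOM oxygen (its only free ortho position; the bulky OTIPS group does not direct) and transmetalation give 17, and under copper catalysis the aryl group is delivered within the magnesium alkoxide 18 to the internal alkyne carbon next to the carbinol carbon, the metal ending on the terminal carbon in the five-membered O–Mg–C=C–C chelate 19, which protonation turns into the 1,1-disubstituted alkene. The closest known reaction type is the copper-catalysed, hydroxyl-directed anti-carbomagnesiation of propargylic alcohols with aryl Grignard reagents, the standard entry to 2-arylallyl alcohols. No ring of the target is closed; the only ring formed is the transient oxamagnesacycle 19, made by alkoxide-tethered delivery to the proximal alkyne carbon and opened on quench. No stereocentre is created, and the carbinol centre of 15 is carried through as a configurationally stable alkoxide, so 20 should keep the (S) configuration. The step needs regioselectivity across the alkyne (aryl on the internal carbon, secured by the alkoxide chelate), site selectivity on the arene (secured by the OMOM-directed metalation) and chemoselectivity over the trisubstituted alkene (which has no neighbouring alkoxide and should not carbometalate); the excess aryl reagent should return 6 on quench for recovery.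

Step 9
Reactants: 20 (3S)-2-{3-methoxy-2-(methoxymethoxy)-4-methyl-5-[(triisopropylsilyl)oxy]phenyl}-6-methylhepta-1,5-dien-3-ol; 21 angelic acid, (2Z)-2-methylbut-2-enoic acid
Product: 23 (3S)-2-{3-methoxy-2-(methoxymethoxy)-4-methyl-5-[(triisopropylsilyl)oxy]phenyl}-6-methylhepta-1,5-dien-3-yl (2Z)-2-methylbut-2-enoate, via mixed anhydride 22 (not isolated)
Conditions: 21, 2,4,6-trichlorobenzoyl chloride, Et3N, toluene, rt; then 20, toluene, 80 °C
Reagents that add atoms: none
Why: Yamaguchi-type mixed-anhydride esterification run without a nucleophilic catalyst, so the alcohol should attack the unhindered angeloyl carbonyl without Z→E isomerisation, and the stereocentre is retained because its C–O bond is not broken.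

Step 10
Reactants: 23 (3S)-2-{3-methoxy-2-(methoxymethoxy)-4-methyl-5-[(triisopropylsilyl)oxy]phenyl}-6-methylhepta-1,5-dien-3-yl (2Z)-2-methylbut-2-enoate
Product: 25 (3S)-2-[5-(acetyloxy)-3-methoxy-2-(methoxymethoxy)-4-methylphenyl]-6-methylhepta-1,5-dien-3-yl (2Z)-2-methylbut-2-enoate, via tetrabutylammonium phenoxide 24 (not isolated)
Conditions: TBAF (1.1 equiv), THF, 0 °C; then Ac2O, 0 °C → rt
Reagents that add atoms: acetic anhydride, CC(=O)OC(C)=O; tetrabutylammonium fluoride, [F-].CCCC[N+](CCCC)(CCCC)CCCC (its cation stays only in 24)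
Why: Fluoride cleaves the aryl silyl ether much faster than it affects the esters or the acetal, and the phenoxide is acetylated in the same flask (desilylation, then O-acetylation).

Step 11
Reactants: 25 (3S)-2-[5-(acetyloxy)-3-methoxy-2-(methoxymethoxy)-4-methylphenyl]-6-methylhepta-1,5-dien-3-yl (2Z)-2-methylbut-2-enoate
Product: 26 (3S)-2-[5-(acetyloxy)-2-hydroxy-3-methoxy-4-methylphenyl]-6-methylhepta-1,5-dien-3-yl (2Z)-2-methylbut-2-enoate
Conditions: ZnBr2, n-PrSH, CH2Cl2, 0 °C, short reaction time
Reagents that add atoms: none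
Why: Lewis-acid-assisted thiolysis of the aryl methoxymethyl acetal, in which the phenol is a good leaving group, so cleavage should be fast at 0 °C and spare the aryl acetate, the allylic angelate and both alkenes.

**Compound list**

1 | 3-methoxy-2-methylphenol | COc1cccc(O)c1C | starting material
2 | triisopropyl(3-methoxy-2-methylphenoxy)silane | COc1cccc(O[Si](C(C)C)(C(C)C)C(C)C)c1C | intermediate
3 | {2-methoxy-3-methyl-4-[(triisopropylsilyl)oxy]phenyl}lithium | [Li]c1ccc(O[Si](C(C)C)(C(C)C)C(C)C)c(C)c1OC | intermediate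
4 | lithium trimethoxy{2-methoxy-3-methyl-4-[(triisopropylsilyl)oxy]phenyl}borate | [Li+].CO[B-](OC)(OC)c1ccc(O[Si](C(C)C)(C(C)C)C(C)C)c(C)c1OC | intermediate
5 | 2-methoxy-3-methyl-4-[(triisopropylsilyl)oxy]phenol | Oc1ccc(O[Si](C(C)C)(C(C)C)C(C)C)c(C)c1OC | intermediate
6 | triisopropyl[3-methoxy-4-(methoxymethoxy)-2-methylphenoxy]silane | COCOc1ccc(O[Si](C(C)C)(C(C)C)C(C)C)c(C)c1OC | intermediate
7 | 4-methylpent-3-enoic acid | CC(C)=CCC(=O)O | starting material
8 | 1-(1H-imidazol-1-yl)-4-methylpent-3-en-1-one | CC(C)=CCC(=O)n1ccnc1 | intermediate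
9 | N-methoxy-N,4-dimethylpent-3-enamide | CC(C)=CCC(=O)N(C)OC | intermediate
10 | ethynyltrimethylsilane | C#C[Si](C)(C)C | starting material
11 | lithium (trimethylsilyl)acetylide | [Li]C#C[Si](C)(C)C | intermediate
12 | lithium 3-[methoxy(methyl)amino]-6-methyl-1-(trimethylsilyl)hept-5-en-1-yn-3-olate | CC(C)=CCC(O[Li])(C#C[Si](C)(C)C)N(C)OC | intermediate
13 | 6-methyl-1-(trimethylsilyl)hept-5-en-1-yn-3-one | CC(C)=CCC(=O)C#C[Si](C)(C)C | intermediate
14 | (3S)-6-methyl-1-(trimethylsilyl)hept-5-en-1-yn-3-ol | C[Si](C)(C)C#C[C@H](CC=C(C)C)O | intermediate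
15 | (3S)-6-methylhept-5-en-1-yn-3-ol | C#C[C@H](CC=C(C)C)O | intermediate
16 | {3-methoxy-2-(methoxymethoxy)-4-methyl-5-[(triisopropylsilyl)oxy]phenyl}lithium | COCOc1c([Li])cc(O[Si](C(C)C)(C(C)C)C(C)C)c(C)c1OC | intermediate
17 | {3-methoxy-2-(methoxymethoxy)-4-methyl-5-[(triisopropylsilyl)oxy]phenyl}magnesium bromide | COCOc1c([Mg]Br)cc(O[Si](C(C)C)(C(C)C)C(C)C)c(C)c1OC | intermediate
18 | chloromagnesium (3S)-6-methylhept-5-en-1-yn-3-olate | C#C[C@H](CC=C(C)C)O[Mg]Cl | intermediate
19 | (5S)-4-{3-methoxy-2-(methoxymethoxy)-4-methyl-5-[(triisopropylsilyl)oxy]phenyl}-5-(3-methylbut-2-en-1-yl)-2,5-dihydro-1,2-oxamagnesole | [Mg]1C=C(c2cc(O[Si](C(C)C)(C(C)C)C(C)C)c(C)c(OC)c2OCOC)[C@H](CC=C(C)C)O1 | intermediate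
20 | (3S)-2-{3-methoxy-2-(methoxymethoxy)-4-methyl-5-[(triisopropylsilyl)oxy]phenyl}-6-methylhepta-1,5-dien-3-ol | C=C(c1cc(O[Si](C(C)C)(C(C)C)C(C)C)c(C)c(OC)c1OCOC)[C@H](CC=C(C)C)O | intermediate
21 | angelic acid, (2Z)-2-methylbut-2-enoic acid | OC(=O)/C(C)=C\C | starting material
22 | (2Z)-2-methylbut-2-enoic 2,4,6-trichlorobenzoic anhydride | O=C(OC(=O)/C(C)=C\C)c1c(Cl)cc(Cl)cc1Cl | intermediate
23 | (3S)-2-{3-methoxy-2-(methoxymethoxy)-4-methyl-5-[(triisopropylsilyl)oxy]phenyl}-6-methylhepta-1,5-dien-3-yl (2Z)-2-methylbut-2-enoate | C=C(c1cc(O[Si](C(C)C)(C(C)C)C(C)C)c(C)c(OC)c1OCOC)[C@H](CC=C(C)C)OC(=O)/C(C)=C\C | intermediate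
24 | tetrabutylammonium 3-methoxy-4-(methoxymethoxy)-2-methyl-5-[(3S)-6-methyl-3-{[(2Z)-2-methylbut-2-enoyl]oxy}hepta-1,5-dien-2-yl]phenolate | C=C(c1cc([O-])c(C)c(OC)c1OCOC)[C@H](CC=C(C)C)OC(=O)/C(C)=C\C.CCCC[N+](CCCC)(CCCC)CCCC | intermediate
25 | (3S)-2-[5-(acetyloxy)-3-methoxy-2-(methoxymethoxy)-4-methylphenyl]-6-methylhepta-1,5-dien-3-yl (2Z)-2-methylbut-2-enoate | C=C(c1cc(OC(C)=O)c(C)c(OC)c1OCOC)[C@H](CC=C(C)C)OC(=O)/C(C)=C\C | intermediate
26 | (3S)-2-[5-(acetyloxy)-2-hydroxy-3-methoxy-4-methylphenyl]-6-methylhepta-1,5-dien-3-yl (2Z)-2-methylbut-2-enoate | C=C(c1cc(OC(C)=O)c(C)c(OC)c1O)[C@H](CC=C(C)C)OC(=O)/C(C)=C\C | target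

**Count and risks**

Total step count: 11. Longest linear sequence: 8 steps (7 to 26, steps 4–11); the arene branch (1 to 26) runs 7 steps.

Steps most likely to fail:

1. Step 8. Aryl transfer from a hindered, electron-rich ortho-alkoxy arylmagnesium reagent may be slow or incomplete, and deprotonation of the terminal alkyne C–H or homocoupling of the aryl reagent may compete. The fallback sets out from 6 and 15 and returns at 20. The same ortho-lithiation of 6 (giving 16) is quenched with iodine to give 1-iodo-3-methoxy-2-(methoxymethoxy)-4-methyl-5-[(triisopropylsilyl)oxy]benzene F1. Alkynol 15 is hydrostannylated with Bu3SnH under Mo(CO)3(CNt-Bu)3 catalysis, which should place tin on the internal alkyne carbon next to the oxygen-bearing carbon, to give (3S)-6-methyl-2-(tributylstannyl)hepta-1,5-dien-3-ol F2. Stille coupling of F1 with F2 (Pd(PPh3)4, CuI, CsF, DMF, 45 °C) should then give 20.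

2. Step 9. The activated angeloyl unit may isomerise from Z to E (tigloyl) during acyl transfer, and acylation of the hindered secondary allylic alcohol may be slow. The fallback sets out from 20 and returns at 23. Alcohol 20 is esterified with 2-[bis(2,2,2-trifluoroethoxy)phosphoryl]propanoic acid (DCC, DMAP, CH2Cl2) to (3S)-2-{3-methoxy-2-(methoxymethoxy)-4-methyl-5-[(triisopropylsilyl)oxy]phenyl}-6-methylhepta-1,5-dien-3-yl 2-[bis(2,2,2-trifluoroethoxy)phosphoryl]propanoate F3 (both epimers at the phosphonate carbon). A Still–Gennari olefination of F3 with acetaldehyde (KHMDS, 18-crown-6, THF, −78 °C) should then build the Z-configured 2-methylbut-2-enoate directly on the substrate and give 23.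

3. Step 11. The aryl acetate may be cleaved or transferred to the thiol, or the acetal may be removed incompletely, when the acetal cleavage is the last operation on the fully acylated compound. The fallback sets out from 23 and returns at 26. The acetal is cleaved one stage earlier, on 23 (ZnBr2, n-PrSH, CH2Cl2, 0 °C), where no aryl ester is present, to give (3S)-2-{2-hydroxy-3-methoxy-4-methyl-5-[(triisopropylsilyl)oxy]phenyl}-6-methylhepta-1,5-dien-3-yl (2Z)-2-methylbut-2-enoate F4. Desilylation (TBAF buffered with AcOH, THF, 0 °C, under argon) gives (3S)-2-(2,5-dihydroxy-3-methoxy-4-methylphenyl)-6-methylhepta-1,5-dien-3-yl (2Z)-2-methylbut-2-enoate F5. Acetylation with one equivalent of Ac2O (pyridine, CH2Cl2, −20 °C) should then take the unhindered hydroxyl flanked by methyl and hydrogen in preference to the hydroxyl flanked by the methoxy group and the branched alkenyl chain, giving 26.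

**Further compounds**

F1 | step 8 | 1-iodo-3-methoxy-2-(methoxymethoxy)-4-methyl-5-[(triisopropylsilyl)oxy]benzene | COCOc1c(I)cc(O[Si](C(C)C)(C(C)C)C(C)C)c(C)c1OC
F2 | step 8 | (3S)-6-methyl-2-(tributylstannyl)hepta-1,5-dien-3-ol | C=C([Sn](CCCC)(CCCC)CCCC)[C@H](CC=C(C)C)O
F3 | step 9 | (3S)-2-{3-methoxy-2-(methoxymethoxy)-4-methyl-5-[(triisopropylsilyl)oxy]phenyl}-6-methylhepta-1,5-dien-3-yl 2-[bis(2,2,2-trifluoroethoxy)phosphoryl]propanoate | C=C(c1cc(O[Si](C(C)C)(C(C)C)C(C)C)c(C)c(OC)c1OCOC)[C@H](CC=C(C)C)OC(=O)C(C)P(=O)(OCC(F)(F)F)OCC(F)(F)F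
F4 | step 11 | (3S)-2-{2-hydroxy-3-methoxy-4-methyl-5-[(triisopropylsilyl)oxy]phenyl}-6-methylhepta-1,5-dien-3-yl (2Z)-2-methylbut-2-enoate | C=C(c1cc(O[Si](C(C)C)(C(C)C)C(C)C)c(C)c(OC)c1O)[C@H](CC=C(C)C)OC(=O)/C(C)=C\C
F5 | step 11 | (3S)-2-(2,5-dihydroxy-3-methoxy-4-methylphenyl)-6-methylhepta-1,5-dien-3-yl (2Z)-2-methylbut-2-enoate | C=C(c1cc(O)c(C)c(OC)c1O)[C@H](CC=C(C)C)OC(=O)/C(C)=C\C
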